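Readings and results were generated by integration with made-up constants.

The beta run, made earlier at a higher charge of L, shows L down to 2.6% at 10.0 s and J draining into D after that, and two chemists disagree over how that draining goes on in two flasks run for longer.

| flask | L | G | remark | time |
|---|---|---|---|---|
| beta | 0.075 M | 1 equiv | run made earlier |  |
| north-east | 0.050 M | 1.00 equiv |  | 3.0 min |
| south | 0.050 M | 1.00 equiv |  | 10 min |

beta run (percent of the L charged)

| time / s | J / % | L / % | D / % |
|---|---|---|---|
| 10.0 | 53.8 | 2.6 | 43.7 |
| 12.0 | 48.7 | 2.4 | 49.0 |
| 15.0 | 43.4 | 2.1 | 54.5 |
| 20.0 | 35.6 | 1.6 | 62.6 |

(scatter of a reading: 0.3 percentage points)

- the numbers in the tables scatter with a standard deviation of 0.3 percentage points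
- what may be going on: L + G -> J + E; J + E -> D

* which of these there is most of at the end, counted by the L in it, north-east (L / J / D)
* which of these there is most of at the end, counted by the L in it, south (L / J / D)
* amount of the one of these that there is most of at the end, in percent of the L charged, north-east
* amount of the one of these that there is most of at the end, in percent of the L charged, south

The first chemist treats cE as frozen, so that J loses the same share in each second, a pseudo-first-order loss: between the first and last readings J falls from 53.8% to 35.6%, which is a half-life of 16.8 s, and that half-life run on to 3.0 min leaves J at 0.0481% in north-east.

The second chemist answers that the first step makes J and E one for one and the draining step removes them one for one, so cJ = cE and cE falls as cJ falls: the loss goes with the square of cJ, and under such a loss the reciprocal 1/cJ climbs at a steady pace. With J as a fraction of the L charged, its reciprocal goes from 1.86 to 2.81 between those readings, and this climb per unit time, divided by the charge of L, is the pairing constant 1.27 /M/s, read from these two readings and on this view steady while cJ falls. The straight line of the beta run, drawn back to time zero, starts from 0.908, and at 0.050 M it climbs 0.0635 /s, slower than in beta, so the second chemist puts J near 8.12% in north-east, far above the first chemist's figure, and near 2.57% in south.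

The forecast takes the second side, on the ground that “J and E are formed and consumed together”, and puts D on top in both flasks, at 91.6% in north-east and 97.3% in south.

The simulation ends north-east with D at 91.6% and J at 8.21%, and south with D at 97.3% and J at 2.58%, which is the second chemist's picture.

    L + G → J + E (k = 47.0 /M/s)
    J + E → D (k = 1.30 /M/s)

South stands 5.8 percentage points in D above north-east for its longer time, and the step from J and E to D is a part of that reason: the extra 7.00 min adds 26.6 to the reciprocal, taking the 8.21% of north-east down to 2.58%. The first chemist's frozen cE holds up inside the short beta stretch it was drawn through, giving J at 15.0 s as 43.8% against a reading of 43.4%. In the neighbour with 0.020 M of L, also at 3.0 min, the pairing constant gives J as 18.2%, and that flask ends with J at 18.6%.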